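## The problem

Target 23 is a hexasubstituted benzene, ring A, with the phloroglucinol pattern. C1 carries a (2R)-2-methylbutanoyl group, C2, C4 and C6 carry free hydroxyls, and C3 and C5 are each joined through one CH2 to C3 of a 6-ethyl-4-hydroxy-5-methyl-2H-pyran-2-one. The three rings are held together only by these two one-carbon bridges between enolic carbons. Such bonds form readily by Mannich and Michael chemistry but reopen by retro-Michael fragmentation under heat, strong acid or strong base, so they belong at the end under mild conditions. The single stereocentre is C2 of the side chain, alpha to the aryl ketone; nothing else in the molecule can induce it, so it must be bought as one enantiomer and kept from enolising in every later step. The free phloroglucinol is easily oxidised in basic aerobic media, the pyranones are vinylogous acid lactones that open in hot aqueous base, and the acyl group can be lost in hot strong acid. The bridging poses no regiochemical question, because the two arms are identical and the two open ring carbons of the acylphloroglucinol are equivalent. The enabling feature is that the acyl-bearing C1 lies beside the oxygen-bearing C2 while C6 on its other side is oxygenated too: an aryne across C1–C2 with an alkoxy group at C6 can take up a carboxylic acid with oxygen at C2 and the acyl carbon at C1, which avoids a Lewis acidic Friedel–Crafts acylation with an alpha-branched chiral acyl donor.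

## Retrosynthesis

**Bridges.** The first cut removes both methylene bridges of 23: the ring A C3–CH2 and C5–CH2 bonds and the two CH2–C3 bonds to the pyranones. This gives acylphloroglucinol 14, two molecules of pyranone 19 and two one-carbon iminium electrophiles. These are the most labile bonds of the target and the cut is fully convergent. In the forward direction the pyranone is first turned completely into Mannich base 20, which eliminates to the methylidene dione 21; ring A of 14 adds to 21 twice, through mono-bridged 22. The reaction must run warm at most, and no free 19 may be present when 21 forms, since 19 would add to 21.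

**Pyranone.** Pyranone 19 is cut at C4–C5 and O1–C2, which gives the silyl enol ether 16 of pentan-3-one 15 and malonyl dichloride 17. This is shorter than assembling the same ring from a 3,5-dioxo ester. Ketone 15 is symmetric, so 16 has no regiochemical ambiguity. The forward reaction is C-acylation to acid chloride 18 followed by closure through the enol oxygen.

**Ring A hydroxyls.** Triol 14 is traced to dimethyl ether 13 by cutting two O–CH3 bonds. Methyl ethers are chosen because they survive the organolithium and fluoride steps, and because the ether on C6 polarises the aryne. The forward reaction must cleave a chelated ortho ether and an unassisted para ether without enolising the ketone.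

**Aryl ketone (key cut).** Ketone 13 is cut at C1–C(acyl) and C2–O, which gives the ortho-silylaryl triflate 8 and (2R)-2-methylbutanoic acid 9. Against a Friedel–Crafts or Fries approach, this cut needs no acid chloride and no Lewis acid, and it delivers the acyl group and the neighbouring free hydroxyl together, on defined carbons. The precursors are a ring with one silyl and one triflate handle and a chiral-pool acid. The forward reaction runs through aryne 10, aryl anion 11 and benzoxetene alkoxide 12. Oxygen must add at the aryne carbon remote from the methoxy group, and the acyl shift must beat protonation.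

**Aryne precursor.** Triflate 8 is cut at the S–O bond (phenol 7), at the C–Si bond and at the carbamate C–O bond, leading through silyl carbamate 6 and carbamate 2 to 3,5-dimethoxyphenol 1. The silicon must sit on the carbon between the phenol oxygen and a methoxy group, which is the site a carbamate-directed lithiation reaches (intermediates 3, 4, 5). A secondary N-isopropyl carbamate is preferred to a tertiary one because it leaves under mild amine base, which spares the electron-rich aryl–silicon bond.

## Roads not taken

Alternative 1: The cut runs through ring A itself, at C2–C3 and C5–C6, so that ring A is closed last between two arms that already carry the pyranones.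
- Forward step: the trimethylsilyl enol ether A1 of a symmetric ketone with a 4-methoxypyranone on each arm would be acylated twice at carbon by malonyl dichloride 17. The resulting cyclohexanetrione would enolise to phloroglucinol A2.
- Merit: both bridges are ordinary C–C bonds laid down before the sensitive phloroglucinol exists. No equilibrating bridging step is needed and no methylene-bis(pyranone) can form. In this respect the alternative is the safer design.
- Weak points:
  - The innate course of this reagent pair is the one used in step 7: after the first C-acylation the enol oxygen closes on the second acid chloride to a 4-hydroxy-2-pyranone. Carbocycle formation needs a second enolisation across the ketone and must outrun that O-closure.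
  - A1 needs its own multistep assembly, and two pyranone methyl ethers have to be removed later.
  - A2 has no acyl group. It would have to be added at the last free ring carbon by Friedel–Crafts acylation with an activated form of 9, in the presence of three phenols and two pyranones. The stereocentre would thus enter under the harshest conditions of the route.
- Comparison: the chosen plan accepts a reversible bridging step. It sets against this a closing reaction in which both open carbons of 14 are equivalent and both must react, an acyl introduction under non-acidic conditions early in the sequence, and fewer steps.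

Alternative 2: The cut is at C4–C5 and O1–C2 of both pyranones, which are grown last on a ring A that already bears two CH2-malonyl units.
- Forward step: tetra-acid chloride A3 would react with two equivalents of silyl enol ether 16 to give the bis-pyranone A4.
- Merit: this is the same dependable ring closure as step 7, and 2-substituted malonyl dichlorides are known to give 3-substituted pyranones. The bridges come from simple benzylic alkylation. In certainty of ring closure it equals the chosen plan, and in avoiding the reversible bridging it is better.
- Weak points:
  - Monosubstituted malonyl dichlorides lose HCl readily to chlorocarbonyl ketenes, and four acid chlorides on one molecule invite cross-reaction between the two ends.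
  - A3 needs at least four steps of its own.
  - A4 again lacks the acyl group. Its one free ring carbon is flanked by two methoxy groups in a pentasubstituted ring, so a hindered Lewis acid acylation with the chiral acyl donor and three ether cleavages in the presence of the pyranones would follow.
- Comparison: the route is longer and linear and sets the stereocentre late. The chosen plan offers convergence and a mild, early acyl transfer.

Alternative 3: This road keeps the same endgame and differs only in how the aryl ketone is made: both bonds to the carbonyl carbon are cut.
- Forward step: borinic ester A6, built from lithiated 1,3,5-trimethoxybenzene A5 and an enantioenriched sec-butylboron unit, would react with a dichloromethyl ether and a hindered lithium alkoxide. Aryl and sec-butyl would migrate in turn from boron to carbon with retention, and buffered peroxide would release ketone A7.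
- Merit: A5 is a cheap symmetric arene that needs no regiocontrol, whereas the chosen plan spends three steps on triflate 8. Here the alternative is better. The migrations are stereoretentive, and no enolisable acyl species exists until the ketone is released.
- Weak points:
  - The stereocentre is made and not bought. It would come from asymmetric hydroboration of a gaseous butene, and its purity is limited by that reagent.
  - Boron bound to a 2,6-dimethoxyaryl group is prone to protodeboronation.
  - The double migration with a di-ortho-substituted aryl group is sterically demanding.
  - A7 carries three methyl ethers, so one more ether must be cleaved.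
- Comparison: the chosen plan takes the stereocentre unchanged from acid 9 and delivers the ortho-hydroxyl already free, at the price of a longer arene preparation.

Key step: step 4

Assumption: silyl enol ether 16 is used as its E/Z mixture, since the double-bond geometry disappears when pyranone 19 forms, and acid 9 is bought as the R enantiomer.

## Route

Step 1
Reactants: 1 3,5-dimethoxyphenol
Product: 2 3,5-dimethoxyphenyl propan-2-ylcarbamate
Conditions: iPrNCO, Et3N (cat.), CH2Cl2, rt
Reagents that add atoms: isopropyl isocyanate, CC(C)N=C=O
Why: Amine-catalysed addition of the phenol to the isocyanate (carbamoylation) should give the secondary carbamate, which serves as directing group now and leaves under mild base later.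

Step 2
Reactants: 2 3,5-dimethoxyphenyl propan-2-ylcarbamate
Product: 6 3,5-dimethoxy-2-(trimethylsilyl)phenyl propan-2-ylcarbamate, via N-silyl carbamate 3 (not isolated), via aryllithium 4 (not isolated), via disilyl carbamate 5 (not isolated)
Conditions: TBSOTf, TMEDA, Et2O, 0 °C → rt; n-BuLi, TMEDA, −78 °C; Me3SiCl, −78 °C → rt; aq. NaHSO4
Reagents that add atoms: chlorotrimethylsilane, C[Si](C)(C)Cl
Why: In situ N-silylation masks the N–H, and the carbamate then directs ortho-lithiation (directed ortho-metalation) to C2, the only carbon flanked by both the carbamate and a methoxy group. Me3SiCl traps aryllithium 4 at −78 °C before an anionic Fries shift can set in, and the N–Si bond of 5 is hydrolysed on acidic work-up.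

Step 3
Reactants: 6 3,5-dimethoxy-2-(trimethylsilyl)phenyl propan-2-ylcarbamate
Product: 8 3,5-dimethoxy-2-(trimethylsilyl)phenyl trifluoromethanesulfonate, via silyl phenol 7 (not isolated)
Conditions: DBU, Et2NH, MeCN, 40 °C; then PhNTf2, rt
Reagents that add atoms: N-phenylbis(trifluoromethanesulfonimide), O=S(=O)(N(c1ccccc1)S(=O)(=O)C(F)(F)F)C(F)(F)F
Why: DBU should trigger E1cB loss of isopropyl isocyanate from the N–H carbamate, with Et2NH scavenging it as a urea, and the freed phenoxide is O-sulfonylated in the same flask. This one-pot carbamate cleavage and triflation is the usual last stage of ortho-silylaryl triflate syntheses and avoids handling the acid-sensitive silyl phenol.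

Step 4
Reactants: 8 3,5-dimethoxy-2-(trimethylsilyl)phenyl trifluoromethanesulfonate; 9 (2R)-2-methylbutanoic acid
Product: 13 (2R)-1-(2-hydroxy-4,6-dimethoxyphenyl)-2-methylbutan-1-one, via 3,5-dimethoxybenzyne 10 (not isolated), via aryl ester carbanion 11 (not isolated), via benzoxetene alkoxide 12 (not isolated)
Conditions: CsF, THF, 125 °C (sealed tube)
Reagents that add atoms: none
Why: Fluoride attacks the silicon of 8 and the triflate leaves, giving 3,5-dimethoxybenzyne 10 by 1,2-elimination. The cesium carboxylate of 9 adds through oxygen to the aryne carbon remote from the flanking methoxy group, because this is the more electrophilic, less bent terminus and the negative charge then develops on the carbon beside the C–OMe bond, where the inductive pull of oxygen stabilises it; this gives aryl anion 11. The carbanion of 11 attacks its own ester carbonyl (4-exo-trig) to benzoxetene alkoxide 12, whose ring C–O bond breaks at once to the phenoxide of 13, so the net result is insertion of the aryne into the C–O bond of the acid. The closest known reaction type is the fluoride-induced C–O addition of carboxylic acids to arynes from ortho-silylaryl triflates, which gives ortho-hydroxyaryl ketones when run hot enough for acyl transfer to outrun protonation. No ring remains in the product; the four-membered ring of 12 is transient and its new carbinol centre, formed as either epimer, vanishes on opening. No stereocentre is created: C2 of the side chain comes unchanged from 9, the carboxylate cannot enolise, and the product rests as a cesium phenoxide whose di-ortho-substituted ketone is twisted out of the ring plane and enolises reluctantly. The step needs regioselectivity (oxygen at the distal carbon), secured by the methoxy group on C3 of the aryne, and chemoselectivity (acyl shift before protonation of 11), secured by the intramolecular four-centre path, the heat and the absence of any proton source other than 9 itself.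

Step 5
Reactants: 13 (2R)-1-(2-hydroxy-4,6-dimethoxyphenyl)-2-methylbutan-1-one
Product: 14 (2R)-2-methyl-1-(2,4,6-trihydroxyphenyl)butan-1-one
Conditions: BBr3, CH2Cl2, −78 °C → rt; then H2O
Reagents that add atoms: none
Why: Lewis acid ether cleavage: boron coordinates each methoxy oxygen and bromide attacks the methyl group, the ortho ether being assisted by chelation to the ketone and the para ether needing excess reagent at rt. The ketone is flanked by two ortho oxygens and cannot reach a planar enol, which should keep the stereocentre intact, as it does in Lewis acid chemistry of other acylphloroglucinols.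

Step 6
Reactants: 15 pentan-3-one
Product: 16 trimethyl(pent-2-en-3-yloxy)silane (E/Z mixture)
Conditions: Me3SiCl, Et3N, DMF, 80 °C
Reagents that add atoms: chlorotrimethylsilane, C[Si](C)(C)Cl
Why: Silyl enol ether formation under equilibrating amine conditions; the ketone is symmetric, so only one constitutional isomer can form.

Step 7
Reactants: 16 trimethyl(pent-2-en-3-yloxy)silane; 17 malonyl dichloride
Product: 19 6-ethyl-4-hydroxy-5-methyl-2H-pyran-2-one, via dioxoheptanoyl chloride 18 (not isolated)
Conditions: Et2O, −78 °C → rt
Reagents that add atoms: none
Why: Effenberger pyranone synthesis: the silyl enol ether is C-acylated by one acid chloride to 18 (racemic at C4, which is of no consequence), whose enol oxygen closes on the second acid chloride (6-exo-trig lactonisation), and the ring tautomerises to the 4-hydroxy-2-pyranone.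

Step 8
Reactants: 14 (2R)-2-methyl-1-(2,4,6-trihydroxyphenyl)butan-1-one; 19 6-ethyl-4-hydroxy-5-methyl-2H-pyran-2-one (2 equiv or slightly more)
Product: 23 3,3'-({2,4,6-trihydroxy-5-[(2R)-2-methylbutanoyl]-1,3-phenylene}bis(methylene))bis(6-ethyl-4-hydroxy-5-methyl-2H-pyran-2-one), via Mannich base hydroiodide 20 (not isolated), via methylidenepyrandione 21 (not isolated), via mono-bridged adduct 22 (not isolated)
Conditions: 19, Me2N=CH2+ I− (1 equiv per 19), MeCN, rt; then 14, 50 °C
Reagents that add atoms: N,N-dimethylmethyleneiminium iodide (Eschenmoser's salt), C=[N+](C)C.[I-]
Why: Mannich reaction at C3 of 19 gives 20, which loses dimethylamine (E1cB) to the Michael acceptor 21; ring carbons C3 and C5 of 14 then add in turn through 22, a Friedel–Crafts-type conjugate addition known as the carba-Betti coupling of acylphloroglucinols with pyranones. Converting all of 19 into 20 before 14 is added removes the nucleophile that would otherwise give methylene-bis(pyranone). Both open carbons of 14 are equivalent and both are to be filled, and the weakly acidic ammonium medium leaves the stereocentre alone.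

## Compound list

1 | 3,5-dimethoxyphenol | COc1cc(O)cc(OC)c1 | starting material
2 | 3,5-dimethoxyphenyl propan-2-ylcarbamate | COc1cc(OC)cc(OC(=O)NC(C)C)c1 | intermediate
3 | 3,5-dimethoxyphenyl [tert-butyl(dimethyl)silyl](propan-2-yl)carbamate | COc1cc(OC)cc(OC(=O)N(C(C)C)[Si](C)(C)C(C)(C)C)c1 | intermediate (not isolated)
4 | [2-({[tert-butyl(dimethyl)silyl](propan-2-yl)carbamoyl}oxy)-4,6-dimethoxyphenyl]lithium | [Li]c1c(OC)cc(OC)cc1OC(=O)N(C(C)C)[Si](C)(C)C(C)(C)C | intermediate (not isolated)
5 | 3,5-dimethoxy-2-(trimethylsilyl)phenyl [tert-butyl(dimethyl)silyl](propan-2-yl)carbamate | COc1cc(OC)c([Si](C)(C)C)c(OC(=O)N(C(C)C)[Si](C)(C)C(C)(C)C)c1 | intermediate (not isolated)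
6 | 3,5-dimethoxy-2-(trimethylsilyl)phenyl propan-2-ylcarbamate | COc1cc(OC)c([Si](C)(C)C)c(OC(=O)NC(C)C)c1 | intermediate
7 | 3,5-dimethoxy-2-(trimethylsilyl)phenol (present as its DBU salt) | COc1cc(O)c([Si](C)(C)C)c(OC)c1 | intermediate (not isolated)
8 | 3,5-dimethoxy-2-(trimethylsilyl)phenyl trifluoromethanesulfonate | COc1cc(OC)c([Si](C)(C)C)c(OS(=O)(=O)C(F)(F)F)c1 | intermediate
9 | (2R)-2-methylbutanoic acid | CC[C@@H](C)C(=O)O | starting material
10 | 3,5-dimethoxybenzyne (1,2-didehydro-3,5-dimethoxybenzene) | COC1=CC(OC)=CC#C1 | intermediate (not isolated)
11 | cesium 2,4-dimethoxy-6-{[(2R)-2-methylbutanoyl]oxy}benzen-1-ide | [Cs+].CC[C@@H](C)C(=O)Oc1cc(OC)cc(OC)[c-]1 | intermediate (not isolated)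
12 | cesium 2-[(2R)-butan-2-yl]-3,5-dimethoxy-2H-1-benzoxet-2-olate (either configuration at C2 of the four-membered ring) | [Cs+].CC[C@@H](C)C1([O-])Oc2cc(OC)cc(OC)c21 | intermediate (not isolated)
13 | (2R)-1-(2-hydroxy-4,6-dimethoxyphenyl)-2-methylbutan-1-one | CC[C@@H](C)C(=O)c1c(O)cc(OC)cc1OC | intermediate
14 | (2R)-2-methyl-1-(2,4,6-trihydroxyphenyl)butan-1-one | CC[C@@H](C)C(=O)c1c(O)cc(O)cc1O | intermediate
15 | pentan-3-one | CCC(=O)CC | starting material
16 | trimethyl(pent-2-en-3-yloxy)silane (E/Z mixture) | CC=C(CC)O[Si](C)(C)C | intermediate
17 | malonyl dichloride (propanedioyl dichloride) | O=C(Cl)CC(=O)Cl | starting material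
18 | 4-methyl-3,5-dioxoheptanoyl chloride (racemic) | CCC(=O)C(C)C(=O)CC(=O)Cl | intermediate (not isolated)
19 | 6-ethyl-4-hydroxy-5-methyl-2H-pyran-2-one | CCc1oc(=O)cc(O)c1C | intermediate
20 | 3-[(dimethylamino)methyl]-6-ethyl-4-hydroxy-5-methyl-2H-pyran-2-one hydroiodide | CCc1oc(=O)c(CN(C)C)c(O)c1C.I | intermediate (not isolated)
21 | 6-ethyl-5-methyl-3-methylidene-2H-pyran-2,4(3H)-dione | CCC1=C(C)C(=O)C(=C)C(=O)O1 | intermediate (not isolated)
22 | 6-ethyl-4-hydroxy-5-methyl-3-({2,4,6-trihydroxy-3-[(2R)-2-methylbutanoyl]phenyl}methyl)-2H-pyran-2-one | CC[C@@H](C)C(=O)c1c(O)cc(O)c(Cc2c(O)c(C)c(CC)oc2=O)c1O | intermediate (not isolated)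
23 | 3,3'-({2,4,6-trihydroxy-5-[(2R)-2-methylbutanoyl]-1,3-phenylene}bis(methylene))bis(6-ethyl-4-hydroxy-5-methyl-2H-pyran-2-one) | CCc1oc(=O)c(Cc2c(O)c(Cc3c(O)c(C)c(CC)oc3=O)c(O)c(C(=O)[C@H](C)CC)c2O)c(O)c1C | target

## Step count and risks

Total step count: 8. Longest linear sequence: 6 steps (steps 1 to 5, then step 8); the pyranone branch (steps 6 and 7) joins at step 8.

**Step 4 (key step).**
- What may go wrong: protonation of aryl anion 11 before the acyl shift, which ends in simple O-arylation of the acid; a second arylation of the product phenoxide by further aryne; some erosion of enantiopurity by base-mediated enolisation at 125 °C; and a minor share of oxygen addition at the wrong aryne carbon.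
- Fallback: it sets out from phenol 1 and acid 9. Esterification (DCC, DMAP, CH2Cl2) should give 3,5-dimethoxyphenyl (2R)-2-methylbutanoate F1. A chelation-controlled Fries rearrangement (TiCl4, CH2Cl2, rt to reflux) should then move the acyl group to the carbon between the hydroxyl and a methoxy group. That product is ketone 13, where the route is rejoined.
- F1 is also what the aryne step gives when protonation wins, so such material can be carried forward the same way. The price is a Lewis acid step that the insertion avoids.

**Step 2.**
- What may go wrong: competing metalation at C4 between the two methoxy groups, an anionic Fries shift of the carbamoyl group if the aryllithium warms, and incomplete silylation at a carbon crowded by two oxygen substituents.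
- Fallback: it sets out from phenol 1. Ortho-bromination (NBS, CH2Cl2, −78 °C) should give 2-bromo-3,5-dimethoxyphenol F2, and O-silylation (HMDS, THF, reflux) its silyl ether (2-bromo-3,5-dimethoxyphenoxy)(trimethyl)silane F3. Bromine–lithium exchange (n-BuLi, THF, −100 °C) is followed by a 1,3 shift of silicon from oxygen to carbon (retro-Brook), and the resulting phenoxide is trapped with Tf2O. The route is rejoined at triflate 8.

**Step 5.**
- What may go wrong: incomplete cleavage of the unassisted para-methoxy group, loss of enantiopurity through acid-promoted enolisation during a prolonged reaction, and acid-induced loss of the acyl group.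
- Fallback: it sets out from acid 9 and replaces methyl by benzyl protection. Commercial 3,5-bis(benzyloxy)phenol F4 is brominated (NBS) to 3,5-bis(benzyloxy)-2-bromophenol F5 and silylated (HMDS) to {[3,5-bis(benzyloxy)-2-bromophenyl]oxy}(trimethyl)silane F6. Bromine–lithium exchange with retro-Brook shift and triflation gives 3,5-bis(benzyloxy)-2-(trimethylsilyl)phenyl trifluoromethanesulfonate F7. The same CsF-mediated insertion of 9 should give (2R)-1-[2,4-bis(benzyloxy)-6-hydroxyphenyl]-2-methylbutan-1-one F8. Hydrogenolysis (H2, Pd/C, EtOAc, rt) removes both benzyl groups under neutral conditions and rejoins the route at triol 14.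

**Step 8.**
- What may go wrong: addition of free pyranone to 21 (methylene-bis(pyranone) formation) if the Mannich step is incomplete, stalling after the first bridge at 22, and retro-Michael scrambling of bridges that links two ring A units through a methylene group.
- Fallback: it sets out from triol 14 and reverses the polarity. Treatment with excess Me2N=CH2+ I− should give the bis-Mannich base (2R)-1-{3,5-bis[(dimethylamino)methyl]-2,4,6-trihydroxyphenyl}-2-methylbutan-1-one F9. On heating with pyranone 19 (dioxane, 80 °C) it should lose dimethylamine to ortho-quinone methides on ring A, which C3 of 19 traps. This arrives directly at target 23.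

## Further compounds

F1 | step 4 | 3,5-dimethoxyphenyl (2R)-2-methylbutanoate | CC[C@@H](C)C(=O)Oc1cc(OC)cc(OC)c1
F2 | step 2 | 2-bromo-3,5-dimethoxyphenol | COc1cc(O)c(Br)c(OC)c1
F3 | step 2 | (2-bromo-3,5-dimethoxyphenoxy)(trimethyl)silane | COc1cc(O[Si](C)(C)C)c(Br)c(OC)c1
F4 | step 5 | 3,5-bis(benzyloxy)phenol (commercial) | Oc1cc(OCc2ccccc2)cc(OCc2ccccc2)c1
F5 | step 5 | 3,5-bis(benzyloxy)-2-bromophenol | Oc1cc(OCc2ccccc2)cc(OCc2ccccc2)c1Br
F6 | step 5 | {[3,5-bis(benzyloxy)-2-bromophenyl]oxy}(trimethyl)silane | C[Si](C)(C)Oc1cc(OCc2ccccc2)cc(OCc2ccccc2)c1Br
F7 | step 5 | 3,5-bis(benzyloxy)-2-(trimethylsilyl)phenyl trifluoromethanesulfonate | C[Si](C)(C)c1c(OCc2ccccc2)cc(OCc2ccccc2)cc1OS(=O)(=O)C(F)(F)F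
F8 | step 5 | (2R)-1-[2,4-bis(benzyloxy)-6-hydroxyphenyl]-2-methylbutan-1-one | CC[C@@H](C)C(=O)c1c(O)cc(OCc2ccccc2)cc1OCc1ccccc1
F9 | step 8 | (2R)-1-{3,5-bis[(dimethylamino)methyl]-2,4,6-trihydroxyphenyl}-2-methylbutan-1-one | CC[C@@H](C)C(=O)c1c(O)c(CN(C)C)c(O)c(CN(C)C)c1O
A1 | alternative 1 | 3,3'-[3-(trimethylsilyloxy)pent-2-ene-1,5-diyl]bis(6-ethyl-4-methoxy-5-methyl-2H-pyran-2-one) | CCc1oc(=O)c(CC=C(O[Si](C)(C)C)CCc2c(OC)c(C)c(CC)oc2=O)c(OC)c1C
A2 | alternative 1 | 3,3'-[(2,4,6-trihydroxy-1,3-phenylene)bis(methylene)]bis(6-ethyl-4-methoxy-5-methyl-2H-pyran-2-one) | CCc1oc(=O)c(Cc2c(O)cc(O)c(Cc3c(OC)c(C)c(CC)oc3=O)c2O)c(OC)c1C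
A3 | alternative 2 | 2,2'-[(2,4,6-trimethoxy-1,3-phenylene)bis(methylene)]dipropanedioyl tetrachloride | COc1cc(OC)c(CC(C(=O)Cl)C(=O)Cl)c(OC)c1CC(C(=O)Cl)C(=O)Cl
A4 | alternative 2 | 3,3'-[(2,4,6-trimethoxy-1,3-phenylene)bis(methylene)]bis(6-ethyl-4-hydroxy-5-methyl-2H-pyran-2-one) | CCc1oc(=O)c(Cc2c(OC)cc(OC)c(Cc3c(O)c(C)c(CC)oc3=O)c2OC)c(O)c1C
A5 | alternative 3 | 1,3,5-trimethoxybenzene | COc1cc(OC)cc(OC)c1
A6 | alternative 3 | methyl [(2R)-butan-2-yl](2,4,6-trimethoxyphenyl)borinate | CC[C@@H](C)B(OC)c1c(OC)cc(OC)cc1OC
A7 | alternative 3 | (2R)-2-methyl-1-(2,4,6-trimethoxyphenyl)butan-1-one | CC[C@@H](C)C(=O)c1c(OC)cc(OC)cc1OC
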